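Assumption: step 5 is run with whichever enantiomer of the phosphoric acid delivers the drawn adduct. The sense of induction for this new two-carbon partner cannot be predicted with certainty, so that enantiomer is chosen by trial.

## Analysis of the target

The target is a bis-flavan of the proanthocyanidin class: an upper 5-deoxyflavan-3-ol (ring A with one hydroxyl at C7, pyran ring C, pyrogallol ring B) is joined through C4 to C6' of a lower flavan-3-ol (phloroglucinol-type ring D, pyran ring F, pyrogallol ring E; primed locants). There are five stereocenters in two groups: C2 (R), C3 (S) and C4 (S) are contiguous and all-trans around ring C, so that ring B, the C3 hydroxyl and ring D are all equatorial and rings B and D are cis, whereas C2' (R) and C3' (R) in ring F are cis. Aromatic ring D lies between the two groups, so neither can control the other and each needs its own source of chirality. The free compound has ten phenolic hydroxyls, six of them in two easily oxidized pyrogallol rings, two secondary alcohols, two benzylic aryl ether bonds (O1–C2, O1'–C2') and an acid-labile interflavan bond, which calls for benzyl protection throughout and a neutral final deprotection. The difficulties are the crowding at the C4–C6' bond (C6' sits between two oxygen-bearing carbons), the choice of C6' over C8' for the link, and the less stable 2,3-cis arrangement in ring F. The strategy rests on the position of C4: it is doubly benzylic, and its ring A neighbour C4a is ortho to C8a, the carbon that bears O1, so O1, C8a, C4a and C4 form the heterodiene of a ring A o-quinone methide and C2–C3 is the two-carbon unit that closes ring C on it. A second feature is used with it: C6' is para to C8a' and flanked by equivalent oxygens on C5' and C7', so ring D can pass through that step as a symmetrical 2,6-dioxygenated 4-oxyphenyl group, and ring F can then be built on either of its two equivalent free positions, which can only give the 4→6 isomer.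

## Retrosynthetic reasoning

**18 from 17.** All nine phenols are unmasked in the last step by hydrogenolysis of benzyl ethers. This is the only deprotection that is neutral enough for two pyrogallol rings and the interflavan bond, and it fixes benzyl as the single phenol protecting group of the route.

**17 from 16.** Ring F is opened at C4a'–C4'. The forward reaction is an intramolecular epoxy–arene alkylation, in which a ring D carbon ortho to the ether oxygen attacks the terminal carbon of an epoxide. The cut is placed here because that carbon is activated by three oxygens, because the two ortho positions of ring D in 16 are equivalent, and because neither C2' nor C3' is touched, so the stereochemistry set before is simply carried into ring F.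

**16 from 13 and 15.** The aryl ether bond O1'–C2' is cut next. A Mitsunobu etherification of the ring D phenol of 13 with the benzylic hydroxyl of epoxy alcohol 15 makes it with inversion at C2'. This turns an erythro epoxy alcohol into the threo ether that maps onto the 2,3-cis flavan, and it joins the two halves late.

**15 from 14, and 14 from 6.** Both stereocenters of 15 come from a Sharpless kinetic resolution of racemic allylic alcohol 14, which gives the erythro epoxy alcohol from the fast-reacting enantiomer. 14 is the vinyl Grignard adduct of aldehyde 6.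

**13 from 11.** The C3 hydroxyl is traced back to a C3–silicon bond. A Tamao–Fleming oxidation replaces silicon by oxygen with retention, and the same operation frees the ring D phenol. Carrying the oxygen as silicon is what gives the two-carbon partner of the next disconnection the right polarity.

**11 from 5 and 9 through 10.** This is the key disconnection: C3–C4 and O1–C2 are cut together. In the forward direction a chiral phosphoric acid dehydrates benzhydrol 5 to o-quinone methide 10, which adds E-vinylsilane 9 in a [4+2] reaction. Cutting here, and not at the interflavan bond, makes ring C and all three of its stereocenters in one step from two achiral or racemic pieces. It also moves the crowded C4–C6' bond back to a simple carbonyl addition.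

**9 from 7 and 8, and 7 from 6.** The E-styrylsilane is the hydrosilylation product of arylalkyne 7 with silane 8. 7 is the one-carbon homologue of aldehyde 6, which therefore supplies both pyrogallol rings of the target.

**5 from 2 (through 4) and 3, and 2 from 1.** The C4–C6' bond is cut as the addition of aryllithium 4 to salicylaldehyde 3. 4 comes from directed lithiation of silyl ether 2 between its two benzyloxy groups, and 2 from phenol 1. The bond is made where crowding matters least, and the stereocenter formed is irrelevant because it is destroyed in 10.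

## Alternatives that were turned down

**Alternative 1:** Ring D is disconnected at C4a'–C5' as the Claisen folding of a polyketide chain that is stored as a 4-hydroxy-2-pyranone on C4 of a finished upper flavan. In the forward step Mg(OMe)2 in methanol would open the lactone, and the methylene of an acetonyl side chain would attack the ester so released, aromatizing to acetylphloroglucinol A1.
- For it: the C4–C6' bond exists before ring D does, so no bond has to be made to a carbon flanked by two oxygens. On this point it is stronger than the chosen route, whose key step must bond a carbon that carries a 2,6-disubstituted aryl group. Magnesium-templated folding of such chains is also dependable chemistry.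
- Against it: the step makes no stereocenter, so C2, C3 and C4 must come from a separate synthesis of the upper flavan that also installs the pyranone. A1 has three free phenols and an acetyl group that need about six further steps (condensation with 6, pyran closure, oxygenation at C3', removal of the C4' carbonyl) to become ring F. C2' and C3' would be formed without control from the distant upper unit. The pyran can also close on either hydroxyl next to the acetyl group, one giving the 4→6 and the other the 4→8 isomer.
- Comparison: the chosen strategy offers ring C with three stereocenters in one step, ring F stereocenters from a resolved building block, and 4→6 connectivity by symmetry, in a much shorter sequence.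

**Alternative 2:** Ring C is disconnected at C3–C4 as a pinacol coupling. SmI2 would reduce a diaryl ketone carbonyl between rings A and D to its ketyl, which adds to an aldehyde tethered through O1 and gives the cis-3,4-diol A2 with a tertiary hydroxyl at C4.
- For it: the route is fully convergent on a complete, brominated lower flavan from the chiral pool, so C2', C3' and the 4→6 link are settled before the key step. Here it is stronger than the chosen strategy, which needs three later steps and a kinetic resolution for ring F. Ketyl–aldehyde closures to cis diols are also well established.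
- Against it: A2 carries one oxygen too many. The tertiary, doubly benzylic C4 hydroxyl must be removed by ionic reduction, and a hydride enters the C4 cation anti to the C3 oxygen, which would leave ring D cis to the C3 hydroxyl, the wrong relationship. The aldehyde partner has its C2 stereocenter α to the carbonyl and flanked by an aryl and an aryloxy group, so it is prone to enolization and to loss of aryloxide. The ketone between ring A and the fully substituted ring D still requires acylation at the crowded C6'.
- Comparison: the chosen strategy delivers C4 with its hydrogen and its configuration directly, and keeps C2 out of any enolizable position.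

**Alternative 3:** Ring D is disconnected at C4a'–C5' and C8'–C8a' as a Danheiser-type benzannulation. Heating a 3-benzyloxycyclobutenone that carries the upper flavan on its saturated carbon would give a vinylketene, which adds a triisopropylsiloxyalkyne and recloses to phenol A3.
- For it: every position of ring D is placed regiospecifically and its three oxygens emerge differentiated (free hydroxyl at C5', silyl ether at C8a', benzyl ether at C7'), with C2'–C4' and both lower stereocenters arriving on the alkyne. For differentiating the ring D oxygens it is stronger than the chosen route, which relies on symmetry and one silyl ether.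
- Against it: both partners are long to make. The cyclobutenone must already hold the protected upper flavan with its three stereocenters, attached through a bond as crowded as the one it avoids. The siloxyalkyne carries two protected stereocenters and has to be made by ynolate silylation. The thermal cascade passes through a vinylketene next to the doubly benzylic C4–H. The key step again sets no stereocenter, and ring F still has to be closed afterwards.
- Comparison: the chosen strategy is far shorter, and its key step is the one that creates stereochemistry.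

Key step: step 5

## Route

Step 1
Reactants: 1 3,5-bis(benzyloxy)phenol
Product: 2 [3,5-bis(benzyloxy)phenoxy]tri(propan-2-yl)silane
Conditions: i-Pr3SiCl, imidazole, DMF, rt
Reagents that add atoms: triisopropylsilyl chloride, CC(C)[Si](Cl)(C(C)C)C(C)C
Why: O-silylation of a phenol; the triisopropylsilyl ether tolerates butyllithium, is too hindered and too weakly coordinating to direct metalation, and is later removed by fluoride without touching benzyl ethers.

Step 2
Reactants: 2 [3,5-bis(benzyloxy)phenoxy]tri(propan-2-yl)silane; 3 4-(benzyloxy)-2-hydroxybenzaldehyde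
Product: 5 rac-[4-(benzyloxy)-2-hydroxyphenyl]{2,6-bis(benzyloxy)-4-[(triisopropylsilyl)oxy]phenyl}methanol, via aryllithium 4 (not isolated)
Conditions: 2 (2.2 equiv), n-BuLi (2.1 equiv), THF, 0 °C; then 3, −78 °C → rt; then aq. NH4Cl
Reagents that add atoms: none
Why: Directed ortho-metalation takes place at the carbon between the two benzyloxy groups, which both acidify and chelate it, and the aryllithium adds to the aldehyde (1,2-addition); one equivalent of 4 is spent on the phenol of 3 and returns 2, which is recovered. The carbinol center is formed racemic and is erased when 10 forms in step 5.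

Step 3
Reactants: 6 3,4,5-tris(benzyloxy)benzaldehyde
Product: 7 1,2,3-tris(benzyloxy)-5-ethynylbenzene
Conditions: MeC(O)C(N2)P(O)(OMe)2, K2CO3, MeOH/THF, 0 °C → rt
Reagents that add atoms: dimethyl (1-diazo-2-oxopropyl)phosphonate, CC(=O)C(=[N+]=[N-])P(=O)(OC)OC
Why: Ohira–Bestmann (Seyferth–Gilbert) homologation of an aryl aldehyde to the terminal alkyne under mild carbonate conditions that leave benzyl ethers alone.

Step 4
Reactants: 7 1,2,3-tris(benzyloxy)-5-ethynylbenzene; 8 benzyl(dimethyl)silane
Product: 9 (E)-benzyl(dimethyl){2-[3,4,5-tris(benzyloxy)phenyl]ethenyl}silane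
Conditions: Pt2[(CH2=CHSiMe2)2O]3 (0.5 mol%), P(t-Bu)3 (1 mol%), THF, rt
Reagents that add atoms: none
Why: Platinum-catalysed hydrosilylation of a terminal arylalkyne is a syn addition that places silicon on the terminal carbon; the bulky phosphine suppresses the internal isomer, so the E β-silylstyrene should result.

Step 5
Reactants: 5 rac-[4-(benzyloxy)-2-hydroxyphenyl]{2,6-bis(benzyloxy)-4-[(triisopropylsilyl)oxy]phenyl}methanol; 9 (E)-benzyl(dimethyl){2-[3,4,5-tris(benzyloxy)phenyl]ethenyl}silane
Product: 11 (2R,3S,4S)-3-[benzyl(dimethyl)silyl]-7-(benzyloxy)-4-{2,6-bis(benzyloxy)-4-[(triisopropylsilyl)oxy]phenyl}-2-[3,4,5-tris(benzyloxy)phenyl]chromane, via o-quinone methide 10 (not isolated)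
Conditions: 9 (1.5 equiv), 3,3'-bis(2,4,6-triisopropylphenyl)-1,1'-binaphthyl-2,2'-diyl hydrogen phosphate (10 mol%, the enantiomer that gives (2R,3S,4S)-11), 5 Å MS, PhMe, 0 °C → rt; then Et3N
Reagents that add atoms: none
Why: Proposed new method: the phosphoric acid protonates the benzylic hydroxyl of 5 and dehydration gives the E o-quinone methide 10, hydrogen-bonded to the chiral phosphate; the methide carbon (C4) then attacks the silicon-bearing carbon of 9 while positive charge builds at the carbon that becomes C2, where ring B and the anti-periplanar C–Si bond both stabilize it, and the ring A oxygen closes on C2 in the same asynchronous, suprafacial event. The closest known reaction type is the chiral phosphoric acid catalysed [4+2] cycloaddition of in situ o-quinone methides with styrenes and enol ethers; a vinylsilane has not been shown as the two-carbon partner. Ring C closes as an inverse-electron-demand oxa-[4+2] cycloaddition in which C3–C4 and O1–C2 form together to give the six-membered pyran. C2 and C3 are set relative to each other by the E geometry of 9 (ring B and silicon trans), and C4 is set relative to them by the E geometry of 10 together with an endo orientation of ring B, which puts ring B cis to ring D and silicon trans to both, so all three substituents are equatorial. The absolute configuration at C4, and with it at C2 and C3, is set by the face of 10 that the phosphate pocket leaves open. Regiochemistry is secured by silicon, because an electrophile attacks a vinylsilane at the carbon that bears silicon and here that polarization coincides with benzylic stabilization by ring B. The step needs ring closure to be faster than attack of phosphate or moisture on silicon, which the contact ion pair with the phenolic oxygen held next to C2 and the molecular sieves should secure. The twisted 2,6-bis(benzyloxy)aryl group keeps the methide carbon electrophilic and shields 10 from dimerization.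

Step 6
Reactants: 11 (2R,3S,4S)-3-[benzyl(dimethyl)silyl]-7-(benzyloxy)-4-{2,6-bis(benzyloxy)-4-[(triisopropylsilyl)oxy]phenyl}-2-[3,4,5-tris(benzyloxy)phenyl]chromane
Product: 13 (2R,3S,4S)-7-(benzyloxy)-4-[2,6-bis(benzyloxy)-4-hydroxyphenyl]-2-[3,4,5-tris(benzyloxy)phenyl]chroman-3-ol, via fluorosilane 12 (not isolated)
Conditions: Bu4NF (3 equiv), THF, 0 °C; then KHCO3, 30% aq. H2O2, MeOH, 0 → 40 °C
Reagents that add atoms: hydrogen peroxide, OO
Why: Tamao–Fleming oxidation: fluoride removes the benzyl group from silicon and the silyl group from the ring D oxygen, hydroperoxide adds to the activated silicon, and C3 migrates from silicon to oxygen with retention, so the C3 hydroxyl is equatorial and trans to both aryl groups. Benzyl–silicon cleavage at 0 °C should be faster than fluoride-induced β-elimination of the ring oxygen.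

Step 7
Reactants: 6 3,4,5-tris(benzyloxy)benzaldehyde
Product: 14 rac-1-[3,4,5-tris(benzyloxy)phenyl]prop-2-en-1-ol
Conditions: CH2=CHMgBr, THF, 0 °C; then aq. NH4Cl
Reagents that add atoms: vinylmagnesium bromide, C=C[Mg]Br
Why: Grignard 1,2-addition to an aryl aldehyde; the racemic allylic alcohol is resolved in the next step.

Step 8
Reactants: 14 rac-1-[3,4,5-tris(benzyloxy)phenyl]prop-2-en-1-ol
Product: 15 (S)-[(2R)-oxiran-2-yl][3,4,5-tris(benzyloxy)phenyl]methanol
Conditions: Ti(Oi-Pr)4 (10 mol%), L-(+)-diisopropyl tartrate (12 mol%), t-BuOOH (0.5 equiv), 4 Å MS, CH2Cl2, −20 °C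
Reagents that add atoms: tert-butyl hydroperoxide, CC(C)(C)OO
Why: Sharpless kinetic resolution: with the L-(+)-tartrate the R enantiomer of 14 is epoxidized faster and gives the erythro epoxy alcohol, so the carbinol center is selected and the epoxide center is set by the same titanium tartrate complex. The slow S enantiomer of 14 stays behind and is separated.

Step 9
Reactants: 13 (2R,3S,4S)-7-(benzyloxy)-4-[2,6-bis(benzyloxy)-4-hydroxyphenyl]-2-[3,4,5-tris(benzyloxy)phenyl]chroman-3-ol; 15 (S)-[(2R)-oxiran-2-yl][3,4,5-tris(benzyloxy)phenyl]methanol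
Product: 16 (2R,3S,4S)-7-(benzyloxy)-4-[2,6-bis(benzyloxy)-4-{(R)-[(2R)-oxiran-2-yl][3,4,5-tris(benzyloxy)phenyl]methoxy}phenyl]-2-[3,4,5-tris(benzyloxy)phenyl]chroman-3-ol
Conditions: 15 (1.3 equiv), PPh3, i-PrO2CN=NCO2i-Pr, THF, 0 °C → rt
Reagents that add atoms: none
Why: Mitsunobu etherification: the unhindered ring D phenol is the only acidic partner and displaces the oxyphosphonium ion of 15 with inversion, which sets C2' as R and turns the erythro alcohol into the threo ether. The C3 hydroxyl of 13 lies between two aryl-bearing carbons, is activated slowly and reversibly, and cannot be displaced or eliminated from its equatorial position.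

Step 10
Reactants: 16 (2R,3S,4S)-7-(benzyloxy)-4-[2,6-bis(benzyloxy)-4-{(R)-[(2R)-oxiran-2-yl][3,4,5-tris(benzyloxy)phenyl]methoxy}phenyl]-2-[3,4,5-tris(benzyloxy)phenyl]chroman-3-ol
Product: 17 (2R,3S,4S)-7-(benzyloxy)-4-{(2R,3R)-5,7-bis(benzyloxy)-3-hydroxy-2-[3,4,5-tris(benzyloxy)phenyl]chroman-6-yl}-2-[3,4,5-tris(benzyloxy)phenyl]chroman-3-ol
Conditions: BF3·OEt2 (0.3 equiv), CH2Cl2, −78 → −30 °C
Reagents that add atoms: none
Why: Intramolecular Friedel–Crafts epoxy–arene cyclization: the ring D carbon ortho to the new ether oxygen, activated by three oxygens, opens the Lewis acid-bound epoxide at its terminal carbon in the 6-endo mode, which is favoured over 5-exo attack at the hindered, inductively deactivated internal carbon. C2' and C3' are not touched, so the cis relationship fixed in steps 8 and 9 is carried into ring F, and the two ortho positions of ring D are equivalent, so only the 4→6 isomer can form.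

Step 11
Reactants: 17 (2R,3S,4S)-7-(benzyloxy)-4-{(2R,3R)-5,7-bis(benzyloxy)-3-hydroxy-2-[3,4,5-tris(benzyloxy)phenyl]chroman-6-yl}-2-[3,4,5-tris(benzyloxy)phenyl]chroman-3-ol
Product: 18 (2R,3S,4S)-2-(3,4,5-trihydroxyphenyl)-4-[(2R,3R)-3,5,7-trihydroxy-2-(3,4,5-trihydroxyphenyl)chroman-6-yl]chromane-3,7-diol
Conditions: H2 (1 atm), Pd(OH)2/C, THF/MeOH, rt; filtration under argon
Reagents that add atoms: none
Why: Hydrogenolysis of nine aryl benzyl ethers under neutral conditions; the flavan C–O and interflavan bonds are not cleaved under these conditions, and no stereocenter is affected.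

## Compound list

1 | 3,5-bis(benzyloxy)phenol | Oc1cc(OCc2ccccc2)cc(OCc2ccccc2)c1 | starting material
2 | [3,5-bis(benzyloxy)phenoxy]tri(propan-2-yl)silane | CC(C)[Si](C(C)C)(C(C)C)Oc1cc(OCc2ccccc2)cc(OCc2ccccc2)c1 | intermediate
3 | 4-(benzyloxy)-2-hydroxybenzaldehyde | O=Cc1ccc(OCc2ccccc2)cc1O | starting material
4 | {2,6-bis(benzyloxy)-4-[(triisopropylsilyl)oxy]phenyl}lithium | [Li]c1c(OCc2ccccc2)cc(O[Si](C(C)C)(C(C)C)C(C)C)cc1OCc1ccccc1 | intermediate (not isolated)
5 | rac-[4-(benzyloxy)-2-hydroxyphenyl]{2,6-bis(benzyloxy)-4-[(triisopropylsilyl)oxy]phenyl}methanol | Oc1cc(OCc2ccccc2)ccc1C(O)c1c(OCc2ccccc2)cc(O[Si](C(C)C)(C(C)C)C(C)C)cc1OCc1ccccc1 | intermediate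
6 | 3,4,5-tris(benzyloxy)benzaldehyde | O=Cc1cc(OCc2ccccc2)c(OCc2ccccc2)c(OCc2ccccc2)c1 | starting material
7 | 1,2,3-tris(benzyloxy)-5-ethynylbenzene | C#Cc1cc(OCc2ccccc2)c(OCc2ccccc2)c(OCc2ccccc2)c1 | intermediate
8 | benzyl(dimethyl)silane | C[SiH](C)Cc1ccccc1 | starting material
9 | (E)-benzyl(dimethyl){2-[3,4,5-tris(benzyloxy)phenyl]ethenyl}silane | C[Si](C)(Cc1ccccc1)/C=C/c1cc(OCc2ccccc2)c(OCc2ccccc2)c(OCc2ccccc2)c1 | intermediate
10 | (6E)-3-(benzyloxy)-6-({2,6-bis(benzyloxy)-4-[(triisopropylsilyl)oxy]phenyl}methylidene)cyclohexa-2,4-dien-1-one | O=C1C=C(OCc2ccccc2)C=C/C1=C\c1c(OCc2ccccc2)cc(O[Si](C(C)C)(C(C)C)C(C)C)cc1OCc1ccccc1 | intermediate (not isolated)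
11 | (2R,3S,4S)-3-[benzyl(dimethyl)silyl]-7-(benzyloxy)-4-{2,6-bis(benzyloxy)-4-[(triisopropylsilyl)oxy]phenyl}-2-[3,4,5-tris(benzyloxy)phenyl]chromane | C(c1ccccc1)Oc1ccc2c(c1)O[C@H](c1cc(OCc3ccccc3)c(OCc3ccccc3)c(OCc3ccccc3)c1)[C@@H]([Si](C)(C)Cc1ccccc1)[C@@H]2c1c(OCc2ccccc2)cc(O[Si](C(C)C)(C(C)C)C(C)C)cc1OCc1ccccc1 | intermediate
12 | 3,5-bis(benzyloxy)-4-{(2R,3S,4S)-7-(benzyloxy)-3-[fluoro(dimethyl)silyl]-2-[3,4,5-tris(benzyloxy)phenyl]chroman-4-yl}phenol | C(c1ccccc1)Oc1ccc2c(c1)O[C@H](c1cc(OCc3ccccc3)c(OCc3ccccc3)c(OCc3ccccc3)c1)[C@@H]([Si](C)(C)F)[C@@H]2c1c(OCc2ccccc2)cc(O)cc1OCc1ccccc1 | intermediate (not isolated)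
13 | (2R,3S,4S)-7-(benzyloxy)-4-[2,6-bis(benzyloxy)-4-hydroxyphenyl]-2-[3,4,5-tris(benzyloxy)phenyl]chroman-3-ol | C(c1ccccc1)Oc1ccc2c(c1)O[C@H](c1cc(OCc3ccccc3)c(OCc3ccccc3)c(OCc3ccccc3)c1)[C@@H](O)[C@@H]2c1c(OCc2ccccc2)cc(O)cc1OCc1ccccc1 | intermediate
14 | rac-1-[3,4,5-tris(benzyloxy)phenyl]prop-2-en-1-ol | C=CC(O)c1cc(OCc2ccccc2)c(OCc2ccccc2)c(OCc2ccccc2)c1 | intermediate
15 | (S)-[(2R)-oxiran-2-yl][3,4,5-tris(benzyloxy)phenyl]methanol | C1[C@@H](O1)[C@H](c2cc(OCc3ccccc3)c(OCc3ccccc3)c(OCc3ccccc3)c2)O | intermediate
16 | (2R,3S,4S)-7-(benzyloxy)-4-[2,6-bis(benzyloxy)-4-{(R)-[(2R)-oxiran-2-yl][3,4,5-tris(benzyloxy)phenyl]methoxy}phenyl]-2-[3,4,5-tris(benzyloxy)phenyl]chroman-3-ol | C(c1ccccc1)Oc1ccc2c(c1)O[C@H](c1cc(OCc3ccccc3)c(OCc3ccccc3)c(OCc3ccccc3)c1)[C@@H](O)[C@@H]2c1c(OCc2ccccc2)cc(O[C@H](c2cc(OCc3ccccc3)c(OCc3ccccc3)c(OCc3ccccc3)c2)[C@H]2CO2)cc1OCc1ccccc1 | intermediate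
17 | (2R,3S,4S)-7-(benzyloxy)-4-{(2R,3R)-5,7-bis(benzyloxy)-3-hydroxy-2-[3,4,5-tris(benzyloxy)phenyl]chroman-6-yl}-2-[3,4,5-tris(benzyloxy)phenyl]chroman-3-ol | C(c1ccccc1)Oc1ccc2c(c1)O[C@H](c1cc(OCc3ccccc3)c(OCc3ccccc3)c(OCc3ccccc3)c1)[C@@H](O)[C@@H]2c1c(OCc2ccccc2)cc2c(c1OCc1ccccc1)C[C@@H](O)[C@@H](c1cc(OCc3ccccc3)c(OCc3ccccc3)c(OCc3ccccc3)c1)O2 | intermediate
18 | (2R,3S,4S)-2-(3,4,5-trihydroxyphenyl)-4-[(2R,3R)-3,5,7-trihydroxy-2-(3,4,5-trihydroxyphenyl)chroman-6-yl]chromane-3,7-diol | Oc1ccc2c(c1)O[C@H](c1cc(O)c(O)c(O)c1)[C@@H](O)[C@@H]2c1c(O)cc2c(c1O)C[C@@H](O)[C@@H](c1cc(O)c(O)c(O)c1)O2 | target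

## Step count and least certain steps

Total step count: 11. Longest linear sequence: 7 steps (1, 2, 5, 6, 9, 10, 11 from compound 1; the same length from compound 6 through steps 3 and 4).

**Step 5 (key step).**
- What may go wrong: loss of the silyl group from the β-silyl benzylic cation before the ring closes, through attack of phosphate or moisture on silicon, which would give an open-chain propene instead of ring C. Slow addition at the crowded methide carbon could also let 10 condense with itself, and the twisted ring D could fill the catalyst pocket and lower the facial selectivity.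
- Fallback, known chemistry, from 2 back to the route at 13:
  - Commercial natural (2R,3R)-dihydrorobinetin F1 is benzylated on its four phenols (BnBr, K2CO3, DMF, rt) to the tetrabenzyl ether F2.
  - NaBH4 in MeOH/THF reduces the C4 ketone to the 2,3-trans-3,4-trans flavan-3,4-diol F3.
  - BF3·OEt2 in CH2Cl2 at −78 °C ionizes the C4 hydroxyl of F3 to the flavan-4-yl cation stabilized by the C7 oxygen. Arene 2 traps it at its carbon between the two benzyloxy groups, anti to the C3 hydroxyl, to give the silyl ether F4.
  - Bu4NF then frees the phenol and gives 13.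
  - This classical cation arylation gives up the convergence and the catalytic control but keeps every later step.

**Step 6.**
- What may go wrong: fluoride-triggered anti elimination across C3–C2, since silicon and the ring oxygen O1 are anti-periplanar, which would open ring C. Oxidation at the hindered secondary silicon center could also be sluggish.
- Fallback, from 7 back to the route at 13:
  - Alkyne 7 is hydrosilylated with pentamethyldisiloxane under the conditions of step 4 to the vinyldisiloxane F5.
  - The cycloaddition of step 5 with 5 then gives the disiloxanyl adduct F6.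
  - Its silicon–oxygen bond allows a fluoride-free oxidation (KHCO3, H2O2, MeOH/THF, 50 °C) to the silyl ether F4.
  - Bu4NF converts F4 into 13 after the carbon–silicon bond is gone.

**Step 10.**
- What may go wrong: closure in the 5-exo mode at the internal epoxide carbon, or Lewis acid ionization of the benzylic aryl ether at C2'.
- Fallback, from 16 back to the route at 17:
  - Thiophenol and K2CO3 in DMF open the epoxide at its terminal carbon to the hydroxy sulfide F7.
  - NaIO4 gives the sulfoxide F8.
  - (CF3CO)2O in CH2Cl2, followed by aqueous NaHCO3/MeOH, generates a thionium ion at C4' (Pummerer reaction). This ion can only close the six-membered ring on ring D and gives the 4'-phenylsulfanyl bis-flavan F9.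
  - NiCl2·6H2O and NaBH4 remove the sulfur and give 17, leaving the benzyl ethers in place.

**Step 9.**
- What may go wrong: activation of the free C3 hydroxyl of 13 in competition with 15, which would consume reagent and lower conversion. Partial ionization of the benzylic oxyphosphonium ion of 15 could also erode the inversion.
- Fallback, from 11 back to the route at 16, with the order of operations changed so that the C3 oxygen is still masked as silicon during the etherification:
  - Cs2CO3 in DMF/H2O at 40 °C removes only the aryl silyl ether of 11 and gives the phenol F10.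
  - The Mitsunobu reaction with 15 then has a single hydroxyl partner and gives the ether F11.
  - The Tamao–Fleming conditions of step 6, which the epoxide should tolerate at this mild basicity, convert F11 into 16.

**Step 2.**
- What may go wrong: deprotonation of a benzylic OCH2 group and [1,2]-Wittig rearrangement in competition with ring metalation.
- Fallback, from 1 back to the route at 5, with the polarity of the addition reversed:
  - Vilsmeier–Haack formylation of 1 (POCl3, DMF) gives, after separation from the ortho isomer, 2,6-bis(benzyloxy)-4-hydroxybenzaldehyde F12.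
  - Silylation (i-Pr3SiCl, imidazole) gives the aldehyde F13.
  - A further starting material, 5-(benzyloxy)-2-bromophenol F14, is treated with two equivalents of n-BuLi at −78 °C (phenoxide formation, then bromine–lithium exchange), and the resulting aryllithium adds to F13 to give 5.

## Further compounds

F1 | step 5 | (2R,3R)-3,7-dihydroxy-2-(3,4,5-trihydroxyphenyl)-2,3-dihydro-4H-chromen-4-one (dihydrorobinetin) | Oc1ccc2c(c1)O[C@H](c1cc(O)c(O)c(O)c1)[C@@H](O)C2=O
F2 | step 5 | (2R,3R)-7-(benzyloxy)-3-hydroxy-2-[3,4,5-tris(benzyloxy)phenyl]-2,3-dihydro-4H-chromen-4-one | C(c1ccccc1)Oc1ccc2c(c1)O[C@H](c1cc(OCc3ccccc3)c(OCc3ccccc3)c(OCc3ccccc3)c1)[C@@H](O)C2=O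
F3 | step 5 | (2R,3S,4R)-7-(benzyloxy)-2-[3,4,5-tris(benzyloxy)phenyl]chromane-3,4-diol | C(c1ccccc1)Oc1ccc2c(c1)O[C@H](c1cc(OCc3ccccc3)c(OCc3ccccc3)c(OCc3ccccc3)c1)[C@@H](O)[C@@H]2O
F4 | step 5 | (2R,3S,4S)-7-(benzyloxy)-4-{2,6-bis(benzyloxy)-4-[(triisopropylsilyl)oxy]phenyl}-2-[3,4,5-tris(benzyloxy)phenyl]chroman-3-ol | C(c1ccccc1)Oc1ccc2c(c1)O[C@H](c1cc(OCc3ccccc3)c(OCc3ccccc3)c(OCc3ccccc3)c1)[C@@H](O)[C@@H]2c1c(OCc2ccccc2)cc(O[Si](C(C)C)(C(C)C)C(C)C)cc1OCc1ccccc1
F5 | step 6 | (E)-1,1,1,3,3-pentamethyl-3-{2-[3,4,5-tris(benzyloxy)phenyl]ethenyl}disiloxane | C[Si](C)(C)O[Si](C)(C)/C=C/c1cc(OCc2ccccc2)c(OCc2ccccc2)c(OCc2ccccc2)c1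
F6 | step 6 | (2R,3S,4S)-7-(benzyloxy)-4-{2,6-bis(benzyloxy)-4-[(triisopropylsilyl)oxy]phenyl}-3-(1,1,3,3,3-pentamethyldisiloxanyl)-2-[3,4,5-tris(benzyloxy)phenyl]chromane | C(c1ccccc1)Oc1ccc2c(c1)O[C@H](c1cc(OCc3ccccc3)c(OCc3ccccc3)c(OCc3ccccc3)c1)[C@@H]([Si](C)(C)O[Si](C)(C)C)[C@@H]2c1c(OCc2ccccc2)cc(O[Si](C(C)C)(C(C)C)C(C)C)cc1OCc1ccccc1
F7 | step 10 | (2R,3S,4S)-7-(benzyloxy)-4-[2,6-bis(benzyloxy)-4-{(1R,2S)-2-hydroxy-3-(phenylsulfanyl)-1-[3,4,5-tris(benzyloxy)phenyl]propoxy}phenyl]-2-[3,4,5-tris(benzyloxy)phenyl]chroman-3-ol | C(c1ccccc1)Oc1ccc2c(c1)O[C@H](c1cc(OCc3ccccc3)c(OCc3ccccc3)c(OCc3ccccc3)c1)[C@@H](O)[C@@H]2c1c(OCc2ccccc2)cc(O[C@H](c2cc(OCc3ccccc3)c(OCc3ccccc3)c(OCc3ccccc3)c2)[C@H](O)CSc2ccccc2)cc1OCc1ccccc1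
F8 | step 10 | (2R,3S,4S)-7-(benzyloxy)-4-[2,6-bis(benzyloxy)-4-{(1R,2S)-2-hydroxy-3-(phenylsulfinyl)-1-[3,4,5-tris(benzyloxy)phenyl]propoxy}phenyl]-2-[3,4,5-tris(benzyloxy)phenyl]chroman-3-ol (both configurations at sulfur) | C(c1ccccc1)Oc1ccc2c(c1)O[C@H](c1cc(OCc3ccccc3)c(OCc3ccccc3)c(OCc3ccccc3)c1)[C@@H](O)[C@@H]2c1c(OCc2ccccc2)cc(O[C@H](c2cc(OCc3ccccc3)c(OCc3ccccc3)c(OCc3ccccc3)c2)[C@H](O)CS(=O)c2ccccc2)cc1OCc1ccccc1
F9 | step 10 | (2R,3S,4S)-7-(benzyloxy)-4-{(2R,3S)-5,7-bis(benzyloxy)-3-hydroxy-4-(phenylsulfanyl)-2-[3,4,5-tris(benzyloxy)phenyl]chroman-6-yl}-2-[3,4,5-tris(benzyloxy)phenyl]chroman-3-ol (both configurations at C4') | C(c1ccccc1)Oc1ccc2c(c1)O[C@H](c1cc(OCc3ccccc3)c(OCc3ccccc3)c(OCc3ccccc3)c1)[C@@H](O)[C@@H]2c1c(OCc2ccccc2)cc2c(c1OCc1ccccc1)C(Sc1ccccc1)[C@@H](O)[C@@H](c1cc(OCc3ccccc3)c(OCc3ccccc3)c(OCc3ccccc3)c1)O2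
F10 | step 9 | 4-{(2R,3S,4S)-3-[benzyl(dimethyl)silyl]-7-(benzyloxy)-2-[3,4,5-tris(benzyloxy)phenyl]chroman-4-yl}-3,5-bis(benzyloxy)phenol | C(c1ccccc1)Oc1ccc2c(c1)O[C@H](c1cc(OCc3ccccc3)c(OCc3ccccc3)c(OCc3ccccc3)c1)[C@@H]([Si](C)(C)Cc1ccccc1)[C@@H]2c1c(OCc2ccccc2)cc(O)cc1OCc1ccccc1
F11 | step 9 | (2R,3S,4S)-3-[benzyl(dimethyl)silyl]-7-(benzyloxy)-4-[2,6-bis(benzyloxy)-4-{(R)-[(2R)-oxiran-2-yl][3,4,5-tris(benzyloxy)phenyl]methoxy}phenyl]-2-[3,4,5-tris(benzyloxy)phenyl]chromane | C(c1ccccc1)Oc1ccc2c(c1)O[C@H](c1cc(OCc3ccccc3)c(OCc3ccccc3)c(OCc3ccccc3)c1)[C@@H]([Si](C)(C)Cc1ccccc1)[C@@H]2c1c(OCc2ccccc2)cc(O[C@H](c2cc(OCc3ccccc3)c(OCc3ccccc3)c(OCc3ccccc3)c2)[C@H]2CO2)cc1OCc1ccccc1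
F12 | step 2 | 2,6-bis(benzyloxy)-4-hydroxybenzaldehyde | O=Cc1c(OCc2ccccc2)cc(O)cc1OCc1ccccc1
F13 | step 2 | 2,6-bis(benzyloxy)-4-[(triisopropylsilyl)oxy]benzaldehyde | O=Cc1c(OCc2ccccc2)cc(O[Si](C(C)C)(C(C)C)C(C)C)cc1OCc1ccccc1
F14 | step 2 | 5-(benzyloxy)-2-bromophenol | Oc1cc(OCc2ccccc2)ccc1Br
A1 | alternative 1 | 1-{3-[(2R,3S,4S)-7-(benzyloxy)-3-hydroxy-2-[3,4,5-tris(benzyloxy)phenyl]chroman-4-yl]-2,4,6-trihydroxyphenyl}ethanone | C(c1ccccc1)Oc1ccc2c(c1)O[C@H](c1cc(OCc3ccccc3)c(OCc3ccccc3)c(OCc3ccccc3)c1)[C@@H](O)[C@@H]2c1c(O)cc(O)c(C(C)=O)c1O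
A2 | alternative 2 | (2R,3R,4R)-7-(benzyloxy)-4-{(2R,3R)-3,5,7-tris(benzyloxy)-8-bromo-2-[3,4,5-tris(benzyloxy)phenyl]chroman-6-yl}-2-[3,4,5-tris(benzyloxy)phenyl]chromane-3,4-diol (cis-3,4-diol, tertiary C4 hydroxyl) | C(c1ccccc1)Oc1ccc2c(c1)O[C@H](c1cc(OCc3ccccc3)c(OCc3ccccc3)c(OCc3ccccc3)c1)[C@@H](O)[C@]2(O)c1c(OCc2ccccc2)c(Br)c2c(c1OCc1ccccc1)C[C@@H](OCc1ccccc1)[C@@H](c1cc(OCc3ccccc3)c(OCc3ccccc3)c(OCc3ccccc3)c1)O2
A3 | alternative 3 | ring D phenol with free C5' hydroxyl, C8a' triisopropylsilyl ether and C7' benzyl ether, carrying the benzylated upper flavan at C6' and an open C4'–C2' chain with a C3' benzyl ether and a C2' tert-butyldimethylsilyl ether at C4a' | C(c1ccccc1)Oc1ccc2c(c1)O[C@H](c1cc(OCc3ccccc3)c(OCc3ccccc3)c(OCc3ccccc3)c1)[C@@H](OCc1ccccc1)[C@@H]2c1c(O)c(C[C@@H](OCc2ccccc2)[C@@H](O[Si](C)(C)C(C)(C)C)c2cc(OCc3ccccc3)c(OCc3ccccc3)c(OCc3ccccc3)c2)c(O[Si](C(C)C)(C(C)C)C(C)C)cc1OCc1ccccc1
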